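**Plan**
- Numbering: the chromone that carries the dimethoxyphenyl ring is O1, C2–C4, C4a, C5–C8, C8a; the dimethoxyphenyl ring is C1'–C6'; the apigenin unit is doubly primed.
- Cuts: O1–C2 (acid cyclodehydration of a 2,4,6-trihydroxyphenyl 1,3-diketone); C4a–C8a of ring A (Claisen folding of a 4-hydroxy-2-pyrone-masked triketo ester); C2–C3 (ester acylation of a pyrone trianion); C3'–C8'' (Suzuki coupling).
- Enabling feature: ring A (C4a, C5, C6, C7, C8, C8a) is a phloroglucinol ring with oxygen on C5, C7 and C8a, hydrogen on C6 and C8 and the acyl carbon C4 on C4a. It is therefore the Claisen-folding product of the chain C4a–C8a, and its two ortho oxygens (C5, C8a) are equivalent.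
- Forward order: apigenin is perbenzylated and iodinated at C8''; Suzuki coupling attaches the benzoate ring; the chain C3–C8a arrives as the trianion of 6-acetonyl-4-hydroxy-2-pyrone; ring A is folded with Mg(OMe)2, the pyranone ring is closed with acid, and hydrogenolysis frees three phenols.
- Stereochemistry: the target has no stereocentre and no stereogenic element that needs control.

Key step: step 7

Remark: the 3'–8'' biaryl axis carries no descriptor in the target, so it is treated as configurationally unspecified and no atroposelective step is planned.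

**Step 1**
Reactants: 1 apigenin
Product: 2 5,7,4'-tri-O-benzylapigenin
Conditions: BnBr (4.5 equiv), K2CO3, DMF, 80 °C
Reagents that add atoms: benzyl bromide, BrCc1ccccc1
Why: Williamson etherification under forcing conditions should alkylate the hydrogen-bonded 5-OH as well, which is needed so that the later iodination goes to C8 and not C6.

**Step 2**
Reactants: 2 5,7,4'-tri-O-benzylapigenin
Product: 3 8-iodo-5,7,4'-tri-O-benzylapigenin
Conditions: I2, CF3CO2Ag, CH2Cl2, 0 °C to rt, dark
Reagents that add atoms: iodine, II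
Why: electrophilic aromatic iodination of fully O-alkylated 5,7-dioxygenated flavones is known to go to C8, the most nucleophilic ring carbon, and the benzyl ethers are inert to the silver-activated iodine.

**Step 3**
Reactants: 4 methyl 3-bromo-4,5-dimethoxybenzoate
Product: 5 methyl 3,4-dimethoxy-5-(4,4,5,5-tetramethyl-1,3,2-dioxaborolan-2-yl)benzoate
Conditions: bis(pinacolato)diboron, PdCl2(dppf) (cat.), KOAc, 1,4-dioxane, 90 °C
Reagents that add atoms: bis(pinacolato)diboron, CC1(C)OB(OC1(C)C)B1OC(C)(C)C(C)(C)O1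
Why: Miyaura borylation of an aryl bromide is routine, and the weak base KOAc leaves the methyl ester untouched.

**Step 4**
Reactants: 3 8-iodo-5,7,4'-tri-O-benzylapigenin; 5 methyl 3,4-dimethoxy-5-(4,4,5,5-tetramethyl-1,3,2-dioxaborolan-2-yl)benzoate
Product: 6 methyl 3-(5,7,4'-tri-O-benzylapigenin-8-yl)-4,5-dimethoxybenzoate
Conditions: Pd(OAc)2 (cat.), SPhos, K3PO4, toluene/H2O, 90 °C
Reagents that add atoms: none
Why: Suzuki–Miyaura coupling with zerovalent palladium formed from Pd(OAc)2 and the bulky biaryl phosphine SPhos is the standard answer to tri-ortho-substituted biaryls, and it puts the robust boronate on the small ring and the iodide on the hindered flavone.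

**Step 5**
Reactants: 7 4-hydroxy-6-methyl-2H-pyran-2-one
Product: 9 4-hydroxy-6-(2-oxopropyl)-2H-pyran-2-one, via dilithiated pyrone dianion 8 (not isolated)
Conditions: LiN(i-Pr)2 (2.2 equiv), THF, −78 °C; then MeC(O)N(OMe)Me, −78 to 0 °C; cold aq. HCl
Reagents that add atoms: N-methoxy-N-methylacetamide, CON(C)C(C)=O
Why: the dianion of the lactone reacts at its C6-methyl carbanion, and acylation with a Weinreb amide (Weinreb ketone synthesis) stops at the chelated tetrahedral adduct, so neither over-addition nor proton transfer from the acidic product can occur before work-up.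

**Step 6**
Reactants: 9 4-hydroxy-6-(2-oxopropyl)-2H-pyran-2-one (3 equiv); 6 methyl 3-(5,7,4'-tri-O-benzylapigenin-8-yl)-4,5-dimethoxybenzoate
Product: 11 6-{4-[3-(5,7,4'-tri-O-benzylapigenin-8-yl)-4,5-dimethoxyphenyl]-2,4-dioxobutyl}-4-hydroxy-2H-pyran-2-one, via trilithiated pyrone trianion 10 (not isolated)
Conditions: 9, LiN(i-Pr)2 (3 equiv per 9), THF, −78 to 0 °C; then 6, 0 °C to rt; cold aq. HCl
Reagents that add atoms: none
Why: this is the Claisen-type terminal acylation of a β-polycarbonyl polyanion by an aromatic ester, in which the last-formed methyl carbanion is the most nucleophilic site, the excess trianion absorbs the acidic proton of the new diketone, and the chromone carbonyl of 6 (a doubly donated vinylogous ester) is a poorer electrophile than the benzoate.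

**Step 7**
Reactants: 11 6-{4-[3-(5,7,4'-tri-O-benzylapigenin-8-yl)-4,5-dimethoxyphenyl]-2,4-dioxobutyl}-4-hydroxy-2H-pyran-2-one
Product: 13 1-[3-(5,7,4'-tri-O-benzylapigenin-8-yl)-4,5-dimethoxyphenyl]-3-(2,4,6-trihydroxyphenyl)propane-1,3-dione, via ring-opened methyl tetraoxononanoate 12 (not isolated)
Conditions: Mg(OMe)2 (excess), MeOH/THF, 65 °C; then cold aq. HCl
Reagents that add atoms: none
Why: Mg(OMe)2 first turns the pyrone hydroxyl and the C2/C4 β-diketone of 11 into magnesium chelates, and methoxide then adds to the lactone carbonyl C8a and opens the ring to the keto ester 12, held as a magnesium polyenolate. The C4a carbanion, flanked by the C4 and C5 carbonyls, attacks the ester carbon C8a, methoxide leaves again, and enolisation gives the aromatic 2,4,6-trihydroxyphenyl ring, so the C4a–C8a bond and ring A form in one operation with no net gain of atoms. The closest known reaction type is the Claisen cyclisation of 3,5,7-triketo esters, and of their 4-hydroxy-2-pyrone forms, to acylphloroglucinols with Mg(OMe)2 in methanol. Ring A closes in the 6-(enolendo)-exo-trig mode and no stereocentre is created. The step needs Claisen closure (C4a to C8a) over aldol closure (C8 to C4, or C6 to C2): the magnesium diketonate at C2/C4 lowers the electrophilicity of both ketones, chelation of the C7/C8a β-keto ester activates the ester, and the anhydrous medium keeps C8a as an ester and not an unreactive carboxylate. Because the new ring has equivalent hydroxyls on C5 and C8a, the following chromone closure has only one possible outcome and this half needs no phenol protection.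

**Step 8**
Reactants: 13 1-[3-(5,7,4'-tri-O-benzylapigenin-8-yl)-4,5-dimethoxyphenyl]-3-(2,4,6-trihydroxyphenyl)propane-1,3-dione
Product: 14 5,7-bis(benzyloxy)-2-[4-(benzyloxy)phenyl]-8-[5-(5,7-dihydroxy-4-oxo-4H-chromen-2-yl)-2,3-dimethoxyphenyl]-4H-chromen-4-one
Conditions: conc. H2SO4 (cat.), AcOH, 50 °C
Reagents that add atoms: none
Why: acid-catalysed cyclodehydration of an ortho-hydroxyaryl 1,3-diketone (the closing stage of a Baker–Venkataraman flavone synthesis) should add a ring A hydroxyl to the aryl ketone C2 and expel water to form O1–C2 and the C2=C3 double bond, with the acid kept dilute and the temperature low to spare the benzyl ethers.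

**Step 9**
Reactants: 14 5,7-bis(benzyloxy)-2-[4-(benzyloxy)phenyl]-8-[5-(5,7-dihydroxy-4-oxo-4H-chromen-2-yl)-2,3-dimethoxyphenyl]-4H-chromen-4-one
Product: 15 5'-methoxybilobetin
Conditions: H2 (1 atm), 10% Pd/C, THF/MeOH, rt
Reagents that add atoms: none
Why: catalytic hydrogenolysis cleaves the three benzyl aryl ethers, while the two methyl ethers and the chromone double bonds should be untouched at ambient pressure and temperature.

**Compound list**
1 | apigenin, 5,7-dihydroxy-2-(4-hydroxyphenyl)-4H-chromen-4-one | O=c1cc(-c2ccc(O)cc2)oc2cc(O)cc(O)c12 | starting material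
2 | 5,7-bis(benzyloxy)-2-[4-(benzyloxy)phenyl]-4H-chromen-4-one (5,7,4'-tri-O-benzylapigenin) | O=c1cc(-c2ccc(OCc3ccccc3)cc2)oc2cc(OCc3ccccc3)cc(OCc3ccccc3)c12 | intermediate
3 | 5,7-bis(benzyloxy)-2-[4-(benzyloxy)phenyl]-8-iodo-4H-chromen-4-one | O=c1cc(-c2ccc(OCc3ccccc3)cc2)oc2c(I)c(OCc3ccccc3)cc(OCc3ccccc3)c12 | intermediate
4 | methyl 3-bromo-4,5-dimethoxybenzoate | COC(=O)c1cc(Br)c(OC)c(OC)c1 | starting material
5 | methyl 3,4-dimethoxy-5-(4,4,5,5-tetramethyl-1,3,2-dioxaborolan-2-yl)benzoate | COC(=O)c1cc(OC)c(OC)c(B2OC(C)(C)C(C)(C)O2)c1 | intermediate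
6 | methyl 3-{5,7-bis(benzyloxy)-2-[4-(benzyloxy)phenyl]-4-oxo-4H-chromen-8-yl}-4,5-dimethoxybenzoate | COC(=O)c1cc(OC)c(OC)c(-c2c(OCc3ccccc3)cc(OCc3ccccc3)c3c(=O)cc(-c4ccc(OCc5ccccc5)cc4)oc23)c1 | intermediate
7 | 4-hydroxy-6-methyl-2H-pyran-2-one (triacetic acid lactone) | CC1=CC(O)=CC(=O)O1 | starting material
8 | dilithium salt of the dianion of 7 (4-oxido, C6-methyl carbanion; not isolated) | [Li+].[Li+].[CH2-]C1=CC([O-])=CC(=O)O1 | intermediate
9 | 4-hydroxy-6-(2-oxopropyl)-2H-pyran-2-one | CC(=O)CC1=CC(O)=CC(=O)O1 | intermediate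
10 | trilithium salt of the trianion of 9 (4-oxido, side-chain CH and terminal CH2 carbanions; not isolated) | [Li+].[Li+].[Li+].[CH2-]C(=O)[CH-]C1=CC([O-])=CC(=O)O1 | intermediate
11 | 6-{4-[3-(5,7-bis(benzyloxy)-2-[4-(benzyloxy)phenyl]-4-oxo-4H-chromen-8-yl)-4,5-dimethoxyphenyl]-2,4-dioxobutyl}-4-hydroxy-2H-pyran-2-one | O=C1C=C(O)C=C(CC(=O)CC(=O)c2cc(OC)c(OC)c(-c3c(OCc4ccccc4)cc(OCc4ccccc4)c4c(=O)cc(-c5ccc(OCc6ccccc6)cc5)oc34)c2)O1 | intermediate
12 | methyl 9-[3-(5,7-bis(benzyloxy)-2-[4-(benzyloxy)phenyl]-4-oxo-4H-chromen-8-yl)-4,5-dimethoxyphenyl]-3,5,7,9-tetraoxononanoate (present as its magnesium enolate, drawn in the neutral keto form; not isolated) | COC(=O)CC(=O)CC(=O)CC(=O)CC(=O)c1cc(OC)c(OC)c(-c2c(OCc3ccccc3)cc(OCc3ccccc3)c3c(=O)cc(-c4ccc(OCc5ccccc5)cc4)oc23)c1 | intermediate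
13 | 1-[3-(5,7-bis(benzyloxy)-2-[4-(benzyloxy)phenyl]-4-oxo-4H-chromen-8-yl)-4,5-dimethoxyphenyl]-3-(2,4,6-trihydroxyphenyl)propane-1,3-dione | O=C(CC(=O)c1cc(OC)c(OC)c(-c2c(OCc3ccccc3)cc(OCc3ccccc3)c3c(=O)cc(-c4ccc(OCc5ccccc5)cc4)oc23)c1)c1c(O)cc(O)cc1O | intermediate
14 | 5,7-bis(benzyloxy)-2-[4-(benzyloxy)phenyl]-8-[5-(5,7-dihydroxy-4-oxo-4H-chromen-2-yl)-2,3-dimethoxyphenyl]-4H-chromen-4-one | COc1cc(-c2cc(=O)c3c(O)cc(O)cc3o2)cc(-c2c(OCc3ccccc3)cc(OCc3ccccc3)c3c(=O)cc(-c4ccc(OCc5ccccc5)cc4)oc23)c1OC | intermediate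
15 | 5'-methoxybilobetin, 8-[5-(5,7-dihydroxy-4-oxo-4H-chromen-2-yl)-2,3-dimethoxyphenyl]-5,7-dihydroxy-2-(4-hydroxyphenyl)-4H-chromen-4-one | COc1cc(-c2cc(=O)c3c(O)cc(O)cc3o2)cc(-c2c(O)cc(O)c3c(=O)cc(-c4ccc(O)cc4)oc23)c1OC | target

**Totals**
Total step count: 9. Longest linear sequence: 7 steps (steps 1, 2, 4, 6, 7, 8, 9 from apigenin).

**Steps most likely to fail**

Step 6. The third deprotonation of 9 may be incomplete or the trilithio species may aggregate; the acidic product may quench unreacted trianion; and the carbanion may add to the chromone carbonyl of 6. The fallback sets out from 6, returns at 11, and needs only the established dianion 8.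
- Ester 6 would be condensed with the lithium enolate of N-methoxy-N-methylacetamide (LiN(i-Pr)2, THF, −78 °C, crossed Claisen condensation) to give 3-[3-(5,7,4'-tri-O-benzylapigenin-8-yl)-4,5-dimethoxyphenyl]-N-methoxy-N-methyl-3-oxopropanamide F1.
- The aryl ketone of F1 would be masked with ethylene glycol (p-TsOH cat., toluene, 60 °C, molecular sieves) as the 1,3-dioxolane 2-{2-[3-(5,7,4'-tri-O-benzylapigenin-8-yl)-4,5-dimethoxyphenyl]-1,3-dioxolan-2-yl}-N-methoxy-N-methylacetamide F2.
- Dianion 8, made from 7 as in step 5 and used in excess, would be acylated by the Weinreb amide F2 (THF, −78 to 0 °C) to give the ketal-protected pyrone 6-(3-{2-[3-(5,7,4'-tri-O-benzylapigenin-8-yl)-4,5-dimethoxyphenyl]-1,3-dioxolan-2-yl}-2-oxopropyl)-4-hydroxy-2H-pyran-2-one F3.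
- Dilute aqueous HCl in THF at rt would release the aryl ketone and deliver 11.

Step 7. Aldol closure (C8 onto C4, or the pyrone carbon C6 onto C2) may compete with the Claisen closure, or methanolysis of the lactone may stall. The fallback sets out from 6, returns at 13, and builds the same diketone by acylating a preformed phloroglucinol ketone.
- Ester 6 would be saponified (LiOH, THF/MeOH/H2O, then HCl) to 3-(5,7,4'-tri-O-benzylapigenin-8-yl)-4,5-dimethoxybenzoic acid F4.
- F4 would be converted with oxalyl chloride and catalytic DMF in CH2Cl2 into 3-(5,7,4'-tri-O-benzylapigenin-8-yl)-4,5-dimethoxybenzoyl chloride F5.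
- Anhydrous 2,4,6-trihydroxyacetophenone, deprotonated with LiN(SiMe3)2 (4.5 equiv, THF, −78 °C) to its tris-phenoxide enolate, would be C-acylated by F5 at the enolate carbon; acidic work-up should give 13 directly.

Step 8. Acid may cleave the 5''-O-benzyl ether, which lies peri to the carbonyl, and the released benzyl cation may alkylate the electron-rich ring A. The fallback sets out from 13, returns at 15, and reverses the order of the last two operations.
- Hydrogenolysis of 13 (H2, 10% Pd/C, THF/MeOH, rt) would give the benzyl-free diketone 1-{3-[5,7-dihydroxy-2-(4-hydroxyphenyl)-4-oxo-4H-chromen-8-yl]-4,5-dimethoxyphenyl}-3-(2,4,6-trihydroxyphenyl)propane-1,3-dione F6.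
- F6 carries no acid-labile group, so it could be cyclodehydrated under forcing conditions (conc. H2SO4 in AcOH, 100 °C) to the target 15.

**Further compounds**
F1 | step 6 | 3-[3-(5,7-bis(benzyloxy)-2-[4-(benzyloxy)phenyl]-4-oxo-4H-chromen-8-yl)-4,5-dimethoxyphenyl]-N-methoxy-N-methyl-3-oxopropanamide | CON(C)C(=O)CC(=O)c1cc(OC)c(OC)c(-c2c(OCc3ccccc3)cc(OCc3ccccc3)c3c(=O)cc(-c4ccc(OCc5ccccc5)cc4)oc23)c1
F2 | step 6 | 2-{2-[3-(5,7-bis(benzyloxy)-2-[4-(benzyloxy)phenyl]-4-oxo-4H-chromen-8-yl)-4,5-dimethoxyphenyl]-1,3-dioxolan-2-yl}-N-methoxy-N-methylacetamide | CON(C)C(=O)CC1(OCCO1)c1cc(OC)c(OC)c(-c2c(OCc3ccccc3)cc(OCc3ccccc3)c3c(=O)cc(-c4ccc(OCc5ccccc5)cc4)oc23)c1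
F3 | step 6 | 6-(3-{2-[3-(5,7-bis(benzyloxy)-2-[4-(benzyloxy)phenyl]-4-oxo-4H-chromen-8-yl)-4,5-dimethoxyphenyl]-1,3-dioxolan-2-yl}-2-oxopropyl)-4-hydroxy-2H-pyran-2-one | O=C1C=C(O)C=C(CC(=O)CC2(OCCO2)c2cc(OC)c(OC)c(-c3c(OCc4ccccc4)cc(OCc4ccccc4)c4c(=O)cc(-c5ccc(OCc6ccccc6)cc5)oc34)c2)O1
F4 | step 7 | 3-{5,7-bis(benzyloxy)-2-[4-(benzyloxy)phenyl]-4-oxo-4H-chromen-8-yl}-4,5-dimethoxybenzoic acid | OC(=O)c1cc(OC)c(OC)c(-c2c(OCc3ccccc3)cc(OCc3ccccc3)c3c(=O)cc(-c4ccc(OCc5ccccc5)cc4)oc23)c1
F5 | step 7 | 3-{5,7-bis(benzyloxy)-2-[4-(benzyloxy)phenyl]-4-oxo-4H-chromen-8-yl}-4,5-dimethoxybenzoyl chloride | O=C(Cl)c1cc(OC)c(OC)c(-c2c(OCc3ccccc3)cc(OCc3ccccc3)c3c(=O)cc(-c4ccc(OCc5ccccc5)cc4)oc23)c1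
F6 | step 8 | 1-{3-[5,7-dihydroxy-2-(4-hydroxyphenyl)-4-oxo-4H-chromen-8-yl]-4,5-dimethoxyphenyl}-3-(2,4,6-trihydroxyphenyl)propane-1,3-dione | O=C(CC(=O)c1cc(OC)c(OC)c(-c2c(O)cc(O)c3c(=O)cc(-c4ccc(O)cc4)oc23)c1)c1c(O)cc(O)cc1O
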